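Feature: in ring B (O, C7–C11), carbons C8–C11 and one of the two C11 methyl groups are the skeleton of 2-methylfuran. The furan oxygen ends as the C8 oxygen, the ring oxygen comes from the C7 tertiary alcohol, and C9=C10 survives as an enone that later takes bromine at C10.
Endgame on ring A: C8–OAc ⇐ caespitol; trans-diequatorial C2–Br/C3–Cl ⇐ C2=C3 alkene, through a cis-fused acetoxonium ion opened by chloride at C3 and an oxidation/reduction/Appel sequence at C2.
Ring B tailoring: C10–Br ⇐ C10–Bpin ⇐ enone (conjugate borylation); C8–OH ⇐ C8 ketone; second C11 methyl ⇐ C11 oxocarbenium ion + AlMe3.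
Key disconnection: O–C11 of the pyranone ⇐ tertiary furyl carbinol (Achmatowicz); C7 ⇐ furyl ketone + Me2Zn (asymmetric); C7–C8 ⇐ Weinreb amide + 5-methyl-2-furyllithium.
Ring order: ring A first, by an enantioselective Diels–Alder reaction that sets C6 and brings C3–CH3. It is carried as its C2=C3 alkene, which AlMe3 leaves alone where a ketal could ionise, and which needs no late desymmetrisation. Ring B second (step 5).
Key step: step 5

Assumption: caespitol numbering is used (ring A = C1–C6 with C6 bearing C7, C2 Br, C3 Cl and CH3; ring B = O, C7 (CH3), C8 (OAc), C9, C10 (Br), C11 (two CH3)). The catalyst antipodes named in steps 1 and 4 are those expected from the accepted facial models, and the mirror-image catalyst would be taken if the sense proved opposite.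

Step 1
Reactants: 1 isoprene, 2 2,2,2-trifluoroethyl acrylate
Product: 3 2,2,2-trifluoroethyl (1S)-4-methylcyclohex-3-ene-1-carboxylate
Conditions: (R)-3,3-diphenyl-1-(2-methylphenyl)tetrahydro-1H,3H-pyrrolo[1,2-c][1,3,2]oxazaborole (10 mol %), HN(SO2CF3)2 (10 mol %), 1 (3 equiv), CH2Cl2, −20 °C
Reagents that add atoms: none
Why: Catalytic enantioselective Diels–Alder reaction: the cationic oxazaborolidinium activates the acrylate and covers its Cα Si face, so isoprene should add para-selectively through its C4 terminus to the Re face, which closes ring A and sets C6 as S.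

Step 2
Reactants: 3 2,2,2-trifluoroethyl (1S)-4-methylcyclohex-3-ene-1-carboxylate
Product: 4 (1S)-N-methoxy-N,4-dimethylcyclohex-3-ene-1-carboxamide
Conditions: MeNH(OMe)·HCl (1.5 equiv), i-PrMgCl (3 equiv), THF, −20 °C; then H2O
Reagents that add atoms: N,O-dimethylhydroxylamine hydrochloride, CNOC.Cl
Why: Weinreb amide formation by aminolysis of the activated trifluoroethyl ester with the chloromagnesium amide, fast enough at −20 °C that the α-stereocentre C6 should not be enolised.

Step 3
Reactants: 4 (1S)-N-methoxy-N,4-dimethylcyclohex-3-ene-1-carboxamide, 5 2-methylfuran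
Product: 7 (5-methylfuran-2-yl)[(1S)-4-methylcyclohex-3-en-1-yl]methanone, via 5-methyl-2-furyllithium 6 (not isolated)
Conditions: 5, n-BuLi, THF, 0 °C; then 4, −78 → 0 °C; then H2O
Reagents that add atoms: none
Why: Weinreb ketone synthesis: 2-methylfuran is lithiated at its only free α-position and the amide takes up one equivalent of the heteroaryllithium only, the carbonyl group being released on work-up, so neither over-addition nor epimerisation at C6 is expected.

Step 4
Reactants: 7 (5-methylfuran-2-yl)[(1S)-4-methylcyclohex-3-en-1-yl]methanone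
Product: 8 (1R)-1-(5-methylfuran-2-yl)-1-[(1S)-4-methylcyclohex-3-en-1-yl]ethan-1-ol
Conditions: Me2Zn (3 equiv), Ti(Oi-Pr)4 (1.2 equiv), N,N′-[(1R,2R)-cyclohexane-1,2-diyl]bis[1-((1S)-2-exo-hydroxy-7,7-dimethylbicyclo[2.2.1]heptan-1-yl)methanesulfonamide] (10 mol %), toluene, rt; then H2O
Reagents that add atoms: dimethylzinc, C[Zn]C
Why: Catalytic asymmetric 1,2-addition of a dialkylzinc to a ketone (titanium bis(sulfonamide) diol catalysis): the catalyst tells the flat furyl group from the sec-alkyl group and should deliver methyl to the Si face of the carbonyl to set C7 as R, and since C6 is already fixed any 7S product is a diastereomer that chromatography can remove.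

Step 5
Reactants: 8 (1R)-1-(5-methylfuran-2-yl)-1-[(1S)-4-methylcyclohex-3-en-1-yl]ethan-1-ol
Product: 10 (2R)-6-hydroxy-2,6-dimethyl-2-[(1S)-4-methylcyclohex-3-en-1-yl]-2H-pyran-3(6H)-one (both C11 epimers), via Z-ene-dione 9 (not isolated)
Conditions: NBS (1.0 equiv, added slowly), NaHCO3 (2 equiv), THF/H2O (4:1), 0 °C
Reagents that add atoms: water, O
Why: NBS brominates the electron-rich 2,5-dialkylfuran, water adds, and the dihydrofuran so formed opens to the Z-ene-dione 9, in which the old furan oxygen is the C8 ketone oxygen; the C7 tertiary hydroxyl then adds to the C11 methyl ketone and forms the O–C11 bond (Achmatowicz rearrangement, well known for tertiary furyl carbinols). Ring B closes by a 6-exo-trig carbonyl addition, helped by the Z geometry of C9=C10 and by the fully substituted C7 (gem-dialkyl effect). The only new stereocentre is the hemiketal carbon C11, which is left uncontrolled because it becomes non-stereogenic in step 7, while C6 and C7 take no part and keep their configuration. The selectivity needed is furan over the trisubstituted C2=C3 alkene of ring A, and it is secured by the much higher nucleophilicity of the dialkylfuran together with one equivalent of NBS at 0 °C. The NaHCO3 buffer removes HBr so that the acid-labile tertiary furfuryl alcohol does not ionise.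

Step 6
Reactants: 10 (2R)-6-hydroxy-2,6-dimethyl-2-[(1S)-4-methylcyclohex-3-en-1-yl]-2H-pyran-3(6H)-one
Product: 11 (6R)-2,6-dimethyl-6-[(1S)-4-methylcyclohex-3-en-1-yl]-5-oxo-5,6-dihydro-2H-pyran-2-yl acetate (both C11 epimers)
Conditions: Ac2O, DMAP (cat.), pyridine, 0 °C → rt
Reagents that add atoms: acetic anhydride, CC(=O)OC(C)=O
Why: DMAP-catalysed O-acylation traps the ring form of the hemiketal, because the tertiary C7 hydroxyl of the open form is far more hindered, and turns C11–OH into a leaving group; both C11 epimers are carried on.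

Step 7
Reactants: 11 (6R)-2,6-dimethyl-6-[(1S)-4-methylcyclohex-3-en-1-yl]-5-oxo-5,6-dihydro-2H-pyran-2-yl acetate
Product: 13 (2R)-2,6,6-trimethyl-2-[(1S)-4-methylcyclohex-3-en-1-yl]-2H-pyran-3(6H)-one, via C11 oxocarbenium aluminate 12 (not isolated)
Conditions: AlMe3 (3 equiv), CH2Cl2, −78 → −20 °C; then H2O
Reagents that add atoms: trimethylaluminium, C[Al](C)C
Why: Oxocarbenium alkylation with an organoaluminium (C-glycosidation type substitution of a ketal acetate): AlMe3 pulls off the acetate and the aluminate returns a methyl group to C11 of ion pair 12, C11 thereby losing its stereogenicity, while the fully substituted C7 rules out oxidopyrylium formation and, together with the low temperature, shields the C8 ketone from 1,2-addition.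

Step 8
Reactants: 13 (2R)-2,6,6-trimethyl-2-[(1S)-4-methylcyclohex-3-en-1-yl]-2H-pyran-3(6H)-one
Product: 14 (2R,5S)-2,6,6-trimethyl-2-[(1S)-4-methylcyclohex-3-en-1-yl]-5-(4,4,5,5-tetramethyl-1,3,2-dioxaborolan-2-yl)oxan-3-one (C10–Bpin axial, cis to ring A)
Conditions: CuCl (5 mol %), NaOt-Bu (10 mol %), bis[2-(diphenylphosphino)phenyl] ether (5 mol %), B2pin2 (1.2 equiv), MeOH (2 equiv), THF, rt
Reagents that add atoms: bis(pinacolato)diboron, CC1(C)OB(OC1(C)C)B1OC(C)(C)C(C)(C)O1
Why: Copper-catalysed conjugate borylation of an enone: in the favoured envelope of 13 (ring oxygen out of plane, C7–CH3 and one C11–CH3 pseudoaxial on the same face, ring A pseudoequatorial) the Cu–Bpin species should attack C10 anti to the neighbouring pseudoaxial C11 methyl, which places boron axial and cis to ring A (10S).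

Step 9
Reactants: 14 (2R,5S)-2,6,6-trimethyl-2-[(1S)-4-methylcyclohex-3-en-1-yl]-5-(pinacolboryl)oxan-3-one
Product: 15 (2R,3R,5S)-2,6,6-trimethyl-2-[(1S)-4-methylcyclohex-3-en-1-yl]-5-(4,4,5,5-tetramethyl-1,3,2-dioxaborolan-2-yl)oxan-3-ol (C8–OH axial, cis to ring A and to Bpin)
Conditions: LiBH(s-Bu)3, THF, −78 → −40 °C; then H2O (non-oxidative work-up)
Reagents that add atoms: none
Why: Diastereoselective ketone reduction with a bulky trialkylborohydride: the axial C10–Bpin group blocks the axial trajectory and the reagent in any case prefers the equatorial one, as in the reduction of 4,4-dimethyl-3-keto terpenoids to axial alcohols, so hydride should enter from the face of the C7 methyl and give the axial 8R alcohol; the work-up is kept non-oxidative to save the C–B bond.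

Step 10
Reactants: 15 (2R,3R,5S)-boryl alcohol
Product: 16 tert-butyldimethylsilyl ether of 15, (2R,3R,5S)
Conditions: TBSOTf, 2,6-lutidine, CH2Cl2, 0 °C
Reagents that add atoms: tert-butyldimethylsilyl triflate, CC(C)(C)[Si](C)(C)OS(=O)(=O)C(F)(F)F
Why: Silylation with the reactive silyl triflate protects the hindered axial C8 hydroxyl against the aryllithium, the hydrides and the oxidant of the following steps.

Step 11
Reactants: 16 tert-butyldimethylsilyl ether of 15
Product: 18 tert-butyl{[(2R,3R,5R)-5-bromo-2,6,6-trimethyl-2-[(1S)-4-methylcyclohex-3-en-1-yl]oxan-3-yl]oxy}dimethylsilane (C10–Br equatorial), via lithium aryl boronate complex 17 (not isolated)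
Conditions: 3,5-(CF3)2C6H3Br, n-BuLi, THF, −78 °C; add 16; then NBS, THF, −78 °C; then H2O
Reagents that add atoms: N-bromosuccinimide, O=C1CCC(=O)N1Br
Why: Stereospecific bromodeboronation of a secondary pinacol boronic ester through its electron-poor aryl boronate complex 17, which reacts with NBS by an SE2 pathway with inversion, so axial C10–B should become equatorial C10–Br (10R); at −78 °C the boronate outruns the ring A alkene for NBS.

Step 12
Reactants: 18 C10 bromide with the ring A alkene
Product: 19 (1R,2R,4S)-4-[(2R,3R,5R)-5-bromo-3-(tert-butyldimethylsilyloxy)-2,6,6-trimethyloxan-2-yl]-2-iodo-1-methylcyclohexyl acetate (C2–I axial, C3–OAc axial, C3–CH3 equatorial)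
Conditions: NIS, AcOH (10 equiv), CH2Cl2, 0 °C, dark
Reagents that add atoms: N-iodosuccinimide, O=C1CCC(=O)N1I; acetic acid, CC(=O)O
Why: Iodoacetoxylation (first stage of the Prévost–Woodward reaction): iodonium formation is reversible and only the iodonium ion anti to the C6 substituent can be opened by acetate at the tertiary C3 in both a Markovnikov and a trans-diaxial (Fürst–Plattner) sense, as in halohydrin formation from limonene, so axial C2–I and axial C3–OAc should result.

Step 13
Reactants: 19 trans-diaxial iodoacetate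
Product: 21 (1S,2S,5S)-5-[(2R,3R,5R)-5-bromo-3-(tert-butyldimethylsilyloxy)-2,6,6-trimethyloxan-2-yl]-2-chloro-2-methylcyclohexyl acetate (C3–Cl equatorial, C3–CH3 axial, C2–OAc equatorial), via acetoxonium tetrafluoroborate 20 (not isolated)
Conditions: AgBF4 (1.05 equiv), CH2Cl2, −40 °C; then n-Bu4NCl (3 equiv), −40 → 0 °C
Reagents that add atoms: tetrabutylammonium chloride, CCCC[N+](CCCC)(CCCC)CCCC.[Cl-]
Why: Prévost–Woodward type ionisation followed by halide opening of the acyloxonium ion: silver removes the axial iodide with anti-periplanar help from the C3 acetate to give the cis-fused ion 20, whose tertiary, axial C3–O bond is the weaker one and whose C2 is neopentyl-like, so chloride should enter at C3 from the face opposite to the departing oxygen and set equatorial C3–Cl with axial CH3 (3S), leaving an equatorial C2 acetate.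

Step 14
Reactants: 21 chloro acetate
Product: 22 (1S,2S,5S)-5-[(2R,3R,5R)-5-bromo-3-(tert-butyldimethylsilyloxy)-2,6,6-trimethyloxan-2-yl]-2-chloro-2-methylcyclohexan-1-ol (C2–OH equatorial)
Conditions: i-Bu2AlH (2.5 equiv), CH2Cl2, −78 °C; then H2O
Reagents that add atoms: none
Why: Reductive cleavage of the acetate with i-Bu2AlH at −78 °C avoids base, under which a chlorohydrin could close to an epoxide or lose HCl, and leaves the halides and the silyl ether alone.

Step 15
Reactants: 22 equatorial chlorohydrin
Product: 23 (2S,5S)-5-[(2R,3R,5R)-5-bromo-3-(tert-butyldimethylsilyloxy)-2,6,6-trimethyloxan-2-yl]-2-chloro-2-methylcyclohexan-1-one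
Conditions: Dess–Martin periodinane, CH2Cl2, rt
Reagents that add atoms: none
Why: Dess–Martin oxidation under neutral conditions removes the wrongly configured C2 carbinol centre without touching the quaternary C3–Cl centre, which cannot epimerise.

Step 16
Reactants: 23 α-chloro ketone
Product: 24 (1R,2S,5S)-5-[(2R,3R,5R)-5-bromo-3-(tert-butyldimethylsilyloxy)-2,6,6-trimethyloxan-2-yl]-2-chloro-2-methylcyclohexan-1-ol (C2–OH axial, cis to Cl)
Conditions: LiBH(s-Bu)3, THF, −78 °C; then H2O
Reagents that add atoms: none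
Why: Bulky trialkylborohydride reduction by equatorial attack, the standard way to axial alcohols next to a fully substituted carbon, should give the axial 2R alcohol, cis to chlorine so that the alkoxide cannot close to an epoxide.

Step 17
Reactants: 24 axial chlorohydrin
Product: 25 {[(2R,3R,5R)-5-bromo-2-[(1S,3S,4S)-3-bromo-4-chloro-4-methylcyclohexyl]-2,6,6-trimethyloxan-3-yl]oxy}(tert-butyl)dimethylsilane (O-TBS-caespitol)
Conditions: CBr4, P(n-C8H17)3, toluene, 60 °C
Reagents that add atoms: carbon tetrabromide, BrC(Br)(Br)Br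
Why: Appel bromination with SN2 inversion of an axial alcohol, the method by which equatorial bromides next to fully substituted carbons are made in brominated terpenoids: bromide displaces the axial oxyphosphonium group from the equatorial side and sets C2–Br equatorial (2S), trans-diequatorial to C3–Cl.

Step 18
Reactants: 25 O-TBS-caespitol
Product: 26 (2R,3R,5R)-5-bromo-2-[(1S,3S,4S)-3-bromo-4-chloro-4-methylcyclohexyl]-2,6,6-trimethyloxan-3-ol (caespitol)
Conditions: HF·pyridine, THF, 0 °C → rt
Reagents that add atoms: none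
Why: Fluoride-mediated desilylation under mildly acidic conditions frees the C8 hydroxyl without base, so that neither the tertiary chloride nor the secondary bromides are eliminated.

Step 19
Reactants: 26 caespitol
Product: 27 8-acetylcaespitol, (2R,3R,5R)-5-bromo-2-[(1S,3S,4S)-3-bromo-4-chloro-4-methylcyclohexyl]-2,6,6-trimethyloxan-3-yl acetate
Conditions: Ac2O, DMAP (cat.), pyridine, rt
Reagents that add atoms: acetic anhydride, CC(=O)OC(C)=O
Why: DMAP-catalysed acetylation of the hindered axial C8 alcohol with retention at C8 gives the target.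

Compound list
1 | isoprene (2-methylbuta-1,3-diene) | C=CC(C)=C | starting material
2 | 2,2,2-trifluoroethyl acrylate | C=CC(=O)OCC(F)(F)F | starting material
3 | 2,2,2-trifluoroethyl (1S)-4-methylcyclohex-3-ene-1-carboxylate | FC(F)(F)COC(=O)[C@H]1CCC(C)=CC1 | intermediate
4 | (1S)-N-methoxy-N,4-dimethylcyclohex-3-ene-1-carboxamide | CON(C)C(=O)[C@H]1CCC(C)=CC1 | intermediate
5 | 2-methylfuran | Cc1ccco1 | starting material
6 | 5-methyl-2-furyllithium | Cc1ccc([Li])o1 | intermediate
7 | (5-methylfuran-2-yl)[(1S)-4-methylcyclohex-3-en-1-yl]methanone | Cc1ccc(o1)C(=O)[C@H]1CCC(C)=CC1 | intermediate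
8 | (1R)-1-(5-methylfuran-2-yl)-1-[(1S)-4-methylcyclohex-3-en-1-yl]ethan-1-ol | Cc1ccc(o1)[C@](C)(O)[C@H]1CCC(C)=CC1 | intermediate
9 | (3Z,6R)-6-hydroxy-6-[(1S)-4-methylcyclohex-3-en-1-yl]hept-3-ene-2,5-dione | CC(=O)/C=C\C(=O)[C@](C)(O)[C@H]1CCC(C)=CC1 | intermediate
10 | (2R)-6-hydroxy-2,6-dimethyl-2-[(1S)-4-methylcyclohex-3-en-1-yl]-2H-pyran-3(6H)-one (C11 epimers) | CC1(O)C=CC(=O)[C@](C)(O1)[C@H]1CCC(C)=CC1 | intermediate
11 | (6R)-2,6-dimethyl-6-[(1S)-4-methylcyclohex-3-en-1-yl]-5-oxo-5,6-dihydro-2H-pyran-2-yl acetate (C11 epimers) | CC(=O)OC1(C)C=CC(=O)[C@](C)(O1)[C@H]1CCC(C)=CC1 | intermediate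
12 | C11 oxocarbenium ion of ring B, acetoxytrimethylaluminate salt | CC1=[O+][C@](C)([C@H]2CCC(C)=CC2)C(=O)C=C1.C[Al-](C)(C)OC(C)=O | intermediate
13 | (2R)-2,6,6-trimethyl-2-[(1S)-4-methylcyclohex-3-en-1-yl]-2H-pyran-3(6H)-one | CC1(C)C=CC(=O)[C@](C)(O1)[C@H]1CCC(C)=CC1 | intermediate
14 | (2R,5S)-2,6,6-trimethyl-2-[(1S)-4-methylcyclohex-3-en-1-yl]-5-(pinacolboryl)oxan-3-one | O=C1C[C@H](B2OC(C)(C)C(C)(C)O2)C(C)(C)O[C@]1(C)[C@H]1CCC(C)=CC1 | intermediate
15 | (2R,3R,5S)-2,6,6-trimethyl-2-[(1S)-4-methylcyclohex-3-en-1-yl]-5-(pinacolboryl)oxan-3-ol | O[C@@H]1C[C@H](B2OC(C)(C)C(C)(C)O2)C(C)(C)O[C@]1(C)[C@H]1CCC(C)=CC1 | intermediate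
16 | tert-butyldimethylsilyl ether of 15 | CC(C)(C)[Si](C)(C)O[C@@H]1C[C@H](B2OC(C)(C)C(C)(C)O2)C(C)(C)O[C@]1(C)[C@H]1CCC(C)=CC1 | intermediate
17 | lithium [3,5-bis(trifluoromethyl)phenyl] boronate complex of 16 | [Li+].CC(C)(C)[Si](C)(C)O[C@@H]1C[C@H]([B-]2(OC(C)(C)C(C)(C)O2)c2cc(cc(c2)C(F)(F)F)C(F)(F)F)C(C)(C)O[C@]1(C)[C@H]1CCC(C)=CC1 | intermediate
18 | tert-butyl{[(2R,3R,5R)-5-bromo-2,6,6-trimethyl-2-[(1S)-4-methylcyclohex-3-en-1-yl]oxan-3-yl]oxy}dimethylsilane | CC(C)(C)[Si](C)(C)O[C@@H]1C[C@@H](Br)C(C)(C)O[C@]1(C)[C@H]1CCC(C)=CC1 | intermediate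
19 | (1R,2R,4S)-4-[(2R,3R,5R)-5-bromo-3-(TBSO)-2,6,6-trimethyloxan-2-yl]-2-iodo-1-methylcyclohexyl acetate | CC(C)(C)[Si](C)(C)O[C@@H]1C[C@@H](Br)C(C)(C)O[C@]1(C)[C@H]1CC[C@@](C)(OC(C)=O)[C@H](I)C1 | intermediate
20 | cis-fused C2,C3-acetoxonium (1,3-dioxolan-2-ylium) tetrafluoroborate, both oxygens on the face of the C6 substituent | CC(C)(C)[Si](C)(C)O[C@@H]1C[C@@H](Br)C(C)(C)O[C@]1(C)[C@H]1CC[C@@]2(C)OC(C)=[O+][C@H]2C1.F[B-](F)(F)F | intermediate
21 | (1S,2S,5S)-5-[(2R,3R,5R)-5-bromo-3-(TBSO)-2,6,6-trimethyloxan-2-yl]-2-chloro-2-methylcyclohexyl acetate | CC(C)(C)[Si](C)(C)O[C@@H]1C[C@@H](Br)C(C)(C)O[C@]1(C)[C@H]1CC[C@](C)(Cl)[C@@H](OC(C)=O)C1 | intermediate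
22 | (1S,2S,5S)-5-[(2R,3R,5R)-5-bromo-3-(TBSO)-2,6,6-trimethyloxan-2-yl]-2-chloro-2-methylcyclohexan-1-ol | CC(C)(C)[Si](C)(C)O[C@@H]1C[C@@H](Br)C(C)(C)O[C@]1(C)[C@H]1CC[C@](C)(Cl)[C@@H](O)C1 | intermediate
23 | (2S,5S)-5-[(2R,3R,5R)-5-bromo-3-(TBSO)-2,6,6-trimethyloxan-2-yl]-2-chloro-2-methylcyclohexan-1-one | CC(C)(C)[Si](C)(C)O[C@@H]1C[C@@H](Br)C(C)(C)O[C@]1(C)[C@H]1CC[C@](C)(Cl)C(=O)C1 | intermediate
24 | (1R,2S,5S)-5-[(2R,3R,5R)-5-bromo-3-(TBSO)-2,6,6-trimethyloxan-2-yl]-2-chloro-2-methylcyclohexan-1-ol | CC(C)(C)[Si](C)(C)O[C@@H]1C[C@@H](Br)C(C)(C)O[C@]1(C)[C@H]1CC[C@](C)(Cl)[C@H](O)C1 | intermediate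
25 | O-TBS-caespitol | CC(C)(C)[Si](C)(C)O[C@@H]1C[C@@H](Br)C(C)(C)O[C@]1(C)[C@H]1CC[C@](C)(Cl)[C@@H](Br)C1 | intermediate
26 | caespitol | O[C@@H]1C[C@@H](Br)C(C)(C)O[C@]1(C)[C@H]1CC[C@](C)(Cl)[C@@H](Br)C1 | intermediate
27 | 8-acetylcaespitol | CC(=O)O[C@@H]1C[C@@H](Br)C(C)(C)O[C@]1(C)[C@H]1CC[C@](C)(Cl)[C@@H](Br)C1 | target

Total step count: 19. Longest linear sequence: 19 steps (from 1 and 2).

Steps most likely to fail

1. Step 13.
- What may go wrong: once the tertiary C3–O bond of the acetoxonium ion loosens, a proton may be lost from C4 or from the C3 methyl faster than chloride is taken up. Chloride may also enter at C2, or the tertiary chloride may re-ionise on warming and drift to the more stable diaxial pattern.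
- Fallback: it sets out from alkene 18 and comes back at 25, so that steps 12–17 are bypassed. Alkene 18 is bromochlorinated directly (NBS, n-Bu4NCl, CH2Cl2, −78 °C → 0 °C), an anti addition.
- This should give 25 only as the lesser component, beside the trans-diaxial O-TBS-2,3-di-epi-caespitol F1 and the trans-diaxial 2-chloro-3-bromo regioisomer F2.
- Only F1 and F2 hold their two halogens anti-periplanar. NaI in acetone should therefore take them back to 18 by anti elimination, while diequatorial 25 survives and is separated. The recovered 18 is put through again.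

2. Step 17.
- What may go wrong: E2 loss of the activated axial oxygen together with the axial hydrogen on C1, a 1,2-shift of the anti-periplanar axial C3 methyl, or simply no substitution because C2 is neopentyl-like.
- Fallback: it sets out from the equatorial alcohol 22 and comes back at 25, bypassing steps 15–17. It replaces inversion of the axial alcohol by retention at the equatorial one.
- Alcohol 22 is sulfonylated (quinoline-8-sulfonyl chloride, DMAP, pyridine) to the quinoline-8-sulfonate of 22 F3. TiBr4 in CH2Cl2 at −78 °C should then chelate the leaving group through N and O and hand bromide to the same face. This front-side substitution is known for secondary cyclic alcohols. The low temperature and short contact are meant to spare the tertiary chloride.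

3. Step 4.
- What may go wrong: slow addition to the α-branched ketone, poor facial selectivity because the sec-alkyl group rivals the furyl group in size, and enolisation that would erode C6.
- Fallback: it sets out from amide 4 (and from 6) and comes back at 8, with the roles of the two carbon groups exchanged. MeMgBr (THF, 0 °C) converts 4 into 1-[(1S)-4-methylcyclohex-3-en-1-yl]ethan-1-one F4.
- Transmetallation of 6 with MgBr2·OEt2 gives (5-methylfuran-2-yl)magnesium bromide F5. F5 is added to F4 in toluene at −78 °C in the presence of one equivalent of a chiral tridentate (N,N,O) aminophenol ligand derived from trans-cyclohexane-1,2-diamine (ligand-mediated asymmetric Grignard addition to a methyl ketone).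
- The reagent now has to tell methyl from sec-alkyl, a larger steric difference, and any 7-epimer is again a separable diastereomer.

Further compounds
F1 | step 13 | O-TBS-2,3-di-epi-caespitol, (2R,3R), C2–Br and C3–Cl trans-diaxial | CC(C)(C)[Si](C)(C)O[C@@H]1C[C@@H](Br)C(C)(C)O[C@]1(C)[C@H]1CC[C@@](C)(Cl)[C@H](Br)C1
F2 | step 13 | 2-chloro-3-bromo regioisomer, (2R,3R), C2–Cl and C3–Br trans-diaxial | CC(C)(C)[Si](C)(C)O[C@@H]1C[C@@H](Br)C(C)(C)O[C@]1(C)[C@H]1CC[C@@](C)(Br)[C@H](Cl)C1
F3 | step 17 | quinoline-8-sulfonate of 22 | CC(C)(C)[Si](C)(C)O[C@@H]1C[C@@H](Br)C(C)(C)O[C@]1(C)[C@H]1CC[C@](C)(Cl)[C@@H](OS(=O)(=O)c2cccc3cccnc23)C1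
F4 | step 4 | 1-[(1S)-4-methylcyclohex-3-en-1-yl]ethan-1-one | CC(=O)[C@H]1CCC(C)=CC1
F5 | step 4 | (5-methylfuran-2-yl)magnesium bromide | Cc1ccc([Mg]Br)o1
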